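**Retrosynthetic overview**

1. Locants are those of the germacrane skeleton: ring C1–C10 (C4/C5 oxirane, C6 ester carbinol, C7 the isopropyl-bearing CH, C8=C9, C10 carbinol), isopropyl C11–C13 on C7. Late disconnections: the C6 ester; C10–OH/C8=C9 from a Mislow–Evans shift of a C8 sulfoxide with C9=C10; isopropyl from isopropenyl.
2. Key disconnection C7–C8: thia-[2,3]-Wittig ring contraction of a 13-membered bis-allyl sulfide in which one sulfur atom bridges C8 and C12.
3. Enabling feature: ring carbon C7 carries the isopropyl group (C11 with its methyl C12) directly beside the allylic tertiary carbinol unit C8=C9–C10(OH). Moving the heteroatom across that allyl unit (C10–O to C8–S) and tying it to C12 makes C12–C11=C7 and C8–C9=C10 the two allyl arms of one sulfide, so a single sulfur closes the large ring, forges C7–C8 and later delivers the C10 oxygen.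
4. The thiacycle comes from Na2S and a bis-allylic dibromide; that chain comes from an epoxy aldehyde (Sharpless epoxidation, C4/C5) plus an alkenyllithium (C7, C11–C13), with C6 set by chelation-controlled ketone reduction; the C8–C5 chain comes from hepta-1,6-diyne by carboalumination (9E) and carbocupration (4Z).
5. Ring order: oxirane (step 7), 13-membered thiacycle (step 17), 10-membered carbocycle by ring contraction (step 18).

Key step: step 18

Remark: the target is read as the (4S,5R,6R,7S,10R,8E) isomer whose oxirane has C3 and C6 on the same side, so the oxirane is derived from a Z-trisubstituted allylic alcohol.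

**Step 1**
Reactants: 1 hepta-1,6-diyne (threefold excess)
Product: 3 ethyl (2E)-3-methyloct-2-en-7-ynoate, via alkenylalane 2 (not isolated)
Conditions: Me3Al, Cp2ZrCl2 (20 mol %), (CH2Cl)2, rt; then ClCO2Et, 0 °C to rt
Reagents that add atoms: trimethylaluminum C[Al](C)C; ethyl chloroformate CCOC(Cl)=O
Why: Zirconium-catalysed syn-carboalumination (Negishi) of one terminal alkyne puts methyl on the internal and aluminium on the terminal carbon, and acylation of the alkenylalane with retention fixes the 9E geometry; the excess of diyne holds the reaction at mono-addition.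

**Step 2**
Reactants: 3 ethyl (2E)-3-methyloct-2-en-7-ynoate
Product: 4 (2E)-3-methyloct-2-en-7-yn-1-ol
Conditions: iBu2AlH, CH2Cl2, −78 °C
Reagents that add atoms: none
Why: iBu2AlH reduces the conjugated ester by 1,2-addition to the allylic alcohol and leaves the terminal alkyne and the E alkene untouched.

**Step 3**
Reactants: 4 (2E)-3-methyloct-2-en-7-yn-1-ol
Product: 5 tert-butyldimethyl{[(2E)-3-methyloct-2-en-7-yn-1-yl]oxy}silane
Conditions: TBSCl, imidazole, CH2Cl2, rt
Reagents that add atoms: tert-butyldimethylsilyl chloride CC(C)(C)[Si](C)(C)Cl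
Why: Standard silylation masks the C8 hydroxyl through the organometallic steps that follow.

**Step 4**
Reactants: 5 tert-butyldimethyl{[(2E)-3-methyloct-2-en-7-yn-1-yl]oxy}silane
Product: 7 methyl (7E)-9-[(tert-butyldimethylsilyl)oxy]-7-methylnon-7-en-2-ynoate, via lithium acetylide 6 (not isolated)
Conditions: n-BuLi, THF, −78 °C; then ClCO2Me
Reagents that add atoms: methyl chloroformate COC(Cl)=O
Why: Deprotonation of the terminal alkyne and C-acylation of the lithium acetylide give the ynoate needed for the carbocupration.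

**Step 5**
Reactants: 7 methyl (7E)-9-[(tert-butyldimethylsilyl)oxy]-7-methylnon-7-en-2-ynoate
Product: 9 methyl (2Z,7E)-9-[(tert-butyldimethylsilyl)oxy]-3,7-dimethylnona-2,7-dienoate, via alkenylcuprate 8 (not isolated)
Conditions: Me2CuLi (from CuI and MeLi), THF, −78 °C; quench at −78 °C with aq. NH4Cl
Reagents that add atoms: lithium dimethylcuprate [Li+].C[Cu-]C
Why: Syn-carbocupration of the ynoate at low temperature and protonation of the alkenylcopper with retention place the new methyl trans to the ester, which gives the Z (nerol-type) C4=C5 alkene.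

**Step 6**
Reactants: 9 methyl (2Z,7E)-9-[(tert-butyldimethylsilyl)oxy]-3,7-dimethylnona-2,7-dienoate
Product: 10 (2Z,7E)-9-[(tert-butyldimethylsilyl)oxy]-3,7-dimethylnona-2,7-dien-1-ol
Conditions: iBu2AlH, CH2Cl2, −78 °C
Reagents that add atoms: none
Why: 1,2-Reduction of the enoate gives the Z allylic alcohol that the asymmetric epoxidation requires, with silyl ether and both alkene geometries unaffected.

**Step 7**
Reactants: 10 (2Z,7E)-9-[(tert-butyldimethylsilyl)oxy]-3,7-dimethylnona-2,7-dien-1-ol
Product: 11 {(2R,3S)-3-[(4E)-6-[(tert-butyldimethylsilyl)oxy]-4-methylhex-4-en-1-yl]-3-methyloxiran-2-yl}methanol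
Conditions: Ti(OiPr)4 (10 mol %), D-(−)-diethyl tartrate (12 mol %), t-BuOOH, 4 Å molecular sieves, CH2Cl2, −20 °C
Reagents that add atoms: tert-butyl hydroperoxide CC(C)(C)OO
Why: Sharpless asymmetric epoxidation is directed by the free primary allylic hydroxyl (the silylated allylic alkene does not react) and with D-(−)-tartrate should give the (2R,3S)-oxirane, the enantiomer of the L-(+)-tartrate product of nerol-type alcohols, which sets C4 (S) and C5 (R) with the cis fusion that comes from the Z alkene.

**Step 8**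
Reactants: 11 {(2R,3S)-3-[(4E)-6-[(tert-butyldimethylsilyl)oxy]-4-methylhex-4-en-1-yl]-3-methyloxiran-2-yl}methanol
Product: 12 (2S,3S)-3-[(4E)-6-[(tert-butyldimethylsilyl)oxy]-4-methylhex-4-en-1-yl]-3-methyloxirane-2-carbaldehyde
Conditions: Dess–Martin periodinane, NaHCO3, CH2Cl2, 0 °C to rt
Reagents that add atoms: none
Why: Buffered Dess–Martin oxidation gives the epoxy aldehyde without acid or base strong enough to open the oxirane (the descriptor at C5 changes by priority only).

**Step 9**
Reactants: 13 prop-2-yn-1-ol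
Product: 15 (2E)-3-iodo-2-methylprop-2-en-1-ol, via alkenylalane 14 (not isolated)
Conditions: Me3Al (3 equiv), Cp2ZrCl2 (25 mol %), CH2Cl2, 0 °C to rt; then I2, THF, −30 °C
Reagents that add atoms: trimethylaluminum C[Al](C)C; iodine II
Why: Zirconium-catalysed syn-carboalumination (Negishi) and iodinolysis with retention give the E alkenyl iodide, with iodine cis to the new methyl.

**Step 10**
Reactants: 15 (2E)-3-iodo-2-methylprop-2-en-1-ol
Product: 16 tert-butyl{[(2E)-3-iodo-2-methylprop-2-en-1-yl]oxy}dimethylsilane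
Conditions: TBSCl, imidazole, CH2Cl2, rt
Reagents that add atoms: tert-butyldimethylsilyl chloride CC(C)(C)[Si](C)(C)Cl
Why: Standard silylation of the primary allylic alcohol.

**Step 11**
Reactants: 16 tert-butyl{[(2E)-3-iodo-2-methylprop-2-en-1-yl]oxy}dimethylsilane; 12 (2S,3S)-epoxy aldehyde
Product: 18 bis-silyl epoxy allylic alcohol as a mixture of C6 epimers, via alkenyllithium 17 (not isolated)
Conditions: 16, t-BuLi (2 equiv), Et2O, −78 °C; then 12, −78 °C; water
Reagents that add atoms: none
Why: Iodine–lithium exchange with retention of the E geometry and 1,2-addition of the alkenyllithium to the aldehyde form the C6–C7 bond; C6 is not controlled here and is corrected in steps 12 and 13.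

**Step 12**
Reactants: 18 bis-silyl epoxy allylic alcohol (C6 epimers)
Product: 19 (2E)-4-[(tert-butyldimethylsilyl)oxy]-1-{(2S,3S)-3-[(4E)-6-[(tert-butyldimethylsilyl)oxy]-4-methylhex-4-en-1-yl]-3-methyloxiran-2-yl}-3-methylbut-2-en-1-one
Conditions: Dess–Martin periodinane, NaHCO3, CH2Cl2, 0 °C to rt
Reagents that add atoms: none
Why: Dess–Martin oxidation converges both epimers on one epoxy enone.

**Step 13**
Reactants: 19 epoxy enone
Product: 20 (1R,2E)-4-[(tert-butyldimethylsilyl)oxy]-1-{(2R,3S)-3-[(4E)-6-[(tert-butyldimethylsilyl)oxy]-4-methylhex-4-en-1-yl]-3-methyloxiran-2-yl}-3-methylbut-2-en-1-ol (4S,5R,6R)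
Conditions: Zn(BH4)2, Et2O, −20 °C
Reagents that add atoms: none
Why: Zn(BH4)2 chelates the ketone and oxirane oxygens, so 1,2-hydride delivery anti to C4 (the face also shielded by the cis C3 chain) should give the erythro (anti) epoxy alcohol, that is 6R beside 5R.

**Step 14**
Reactants: 20 (4S,5R,6R)-epoxy alcohol
Product: 21 tris-silyl ether (C6, C8 and C12 OTBS; 4S,5R,6R)
Conditions: TBSOTf, 2,6-lutidine, CH2Cl2, −78 to 0 °C
Reagents that add atoms: tert-butyldimethylsilyl triflate CC(C)(C)[Si](C)(C)OS(=O)(=O)C(F)(F)F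
Why: A silyl triflate with a hindered base silylates the hindered secondary C6 hydroxyl, and the bulky silyloxy group later controls the face of C7 in the key step.

**Step 15**
Reactants: 21 tris-silyl ether
Product: 22 C8,C12-diol (C6 OTBS; 4S,5R,6R; 9E and 7(11)E)
Conditions: HF·pyridine, excess pyridine, THF, 0 °C
Reagents that add atoms: none
Why: Buffered HF·pyridine cleaves the two unhindered primary allylic silyl ethers much faster than the secondary one flanked by the oxirane and the trisubstituted alkene.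

**Step 16**
Reactants: 22 C8,C12-diol
Product: 23 C8,C12-dibromide (C6 OTBS; 4S,5R,6R; 9E and 7(11)E)
Conditions: CBr4, PPh3, 2,6-lutidine, CH2Cl2, −20 to 0 °C; used at once
Reagents that add atoms: carbon tetrabromide BrC(Br)(Br)Br
Why: The Appel reaction converts both primary allylic alcohols into bromides by SN2 displacement under neutral conditions that the oxirane and the silyl ether tolerate.

**Step 17**
Reactants: 23 C8,C12-dibromide
Product: 26 13-membered thiacycle (sulfur between C8 and C12; C6 OTBS; 4S,5R,6R; 9E and 7(11)E), via C8 thiolate 24 (not isolated), via C12 thiolate 25 (not isolated)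
Conditions: Na2S·9H2O, EtOH–THF, high dilution (slow simultaneous addition), rt
Reagents that add atoms: sodium sulfide [Na+].[Na+].[S-2]
Why: Twofold SN2 thioetherification of the bis-allylic dibromide under high dilution closes the 13-membered ring, a size with little transannular strain in which two E alkenes and the oxirane restrict the chain; either mono-substituted thiolate leads to the same ring.

**Step 18**
Reactants: 26 13-membered thiacycle
Product: 29 (4S,5R,6R,7R,8R,9E)-6-[(tert-butyldimethylsilyl)oxy]-4,5-epoxy-8-(methylsulfanyl)germacra-9,11-diene, via lithio sulfide 27 (not isolated), via lithium thiolate 28 (not isolated)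
Conditions: s-BuLi (1.1 equiv), THF, −78 °C; warm to −30 °C; then MeI, −78 to 0 °C
Reagents that add atoms: iodomethane CI
Why: Proposed new method: s-BuLi removes one α-thio allylic proton at C8, and the lithio sulfide 27 undergoes a suprafacial [2,3]-sigmatropic shift (thia-Wittig rearrangement) through a five-membered envelope C8–S–C12–C11=C7 that forms C7–C8, breaks S–C12 and turns C11=C12 into the isopropenyl group, driven by the exchange of a carbanion for a thiolate; the closest known reaction types are the [2,3]-Wittig ring contraction of 13-membered diallyl ethers to 10-membered carbocyclic alcohols and the [2,3] shift of α-lithiated acyclic diallyl sulfides. The 10-membered carbocycle closes by transannular ring contraction of the 13-membered thiacycle, so the entropic cost of medium-ring formation was already paid in the easier closure of step 17. C7 is controlled by the C6 stereocentre: the C13 methyl on C11 is cis to C6, allylic 1,3-strain therefore holds H6 in the alkene plane, and C8 adds anti to the C6–OSi bond on the face that carries C5 (Felkin-type), which gives the target relationship between C6 and C7. C8 is controlled by the E geometry of C7=C11 together with an exo position of the C9 vinyl group in the envelope, where it avoids the C13 methyl, and this gives the 8R sulfide that the later suprafacial transfer to C10 needs. The step needs lithiation at C8 and not at C12, and a [2,3] and not a [1,2] shift: the C8 methylene is the less hindered one (flanked by a CH= and not by the fully substituted C11), only its anion can reach an unsubstituted alkene terminus, and the low temperature disfavours the radical-pair [1,2] path. Methyl iodide then caps thiolate 28 so that sulfur stays on C8 for step 20.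

**Step 19**
Reactants: 29 isopropenyl methyl sulfide
Product: 30 (4S,5R,6R,7R,8R,9E)-6-[(tert-butyldimethylsilyl)oxy]-4,5-epoxy-8-(methylsulfanyl)germacr-9-ene
Conditions: H2 (1 atm), RhCl(PPh3)3 (15 mol %), benzene, rt
Reagents that add atoms: none
Why: Homogeneous hydrogenation with RhCl(PPh3)3 tolerates the thioether and reduces the 1,1-disubstituted isopropenyl group far faster than the trisubstituted ring alkene; C11 is not stereogenic, so no new stereocentre arises.

**Step 20**
Reactants: 30 isopropyl methyl sulfide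
Product: 33 (4S,5R,6R,7S,10R,8E)-6-[(tert-butyldimethylsilyl)oxy]-4,5-epoxygermacr-8-en-10-ol, via sulfoxide 31 (not isolated), via sulfenate 32 (not isolated)
Conditions: mCPBA (1.0 equiv), NaHCO3, CH2Cl2, −78 °C; then P(OMe)3, Et3N, MeOH, −78 °C to rt
Reagents that add atoms: 3-chloroperbenzoic acid OOC(=O)c1cccc(Cl)c1
Why: Peracid oxidises sulfur far faster than the alkene, and the allylic sulfoxide then undergoes the Mislow–Evans [2,3] shift, in which oxygen passes suprafacially from C8 to C10 (8R to 10R) while C7 takes the outside position away from the C10 methyl (allylic strain) to give the 8E alkene; the phosphite cleaves the sulfenate S–O bond and pulls the equilibrium over.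

**Step 21**
Reactants: 33 silyl-protected allylic alcohol
Product: 34 (4S,5R,6R,7S,10R,8E)-4,5-epoxygermacr-8-ene-6,10-diol
Conditions: Bu4NF, AcOH (1:1), THF, rt
Reagents that add atoms: none
Why: Acetic-acid-buffered fluoride removes the last silyl ether without leaving a free alkoxide that could start a Payne rearrangement of the neighbouring oxirane.

**Step 22**
Reactants: 34 epoxy diol; 35 4-acetoxybenzoic acid
Product: 36 (4S,5R,6R,7S,10R,8E)-4,5-epoxy-10-hydroxygermacr-8-en-6-yl 4-acetoxybenzoate
Conditions: DCC, DMAP, CH2Cl2, 0 °C to rt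
Reagents that add atoms: none
Why: Steglich esterification acylates only the secondary C6 hydroxyl, since the tertiary allylic C10 hydroxyl does not react with the acylpyridinium intermediate, and C6 keeps its configuration.

**Step 23**
Reactants: 36 acetoxybenzoate
Product: 37 (4S,5R,6R,7S,10R,8E)-4,5-epoxy-10-hydroxygermacr-8-en-6-yl 4-hydroxybenzoate (CNP0278889.1)
Conditions: pyrrolidine, CH2Cl2, 0 °C
Reagents that add atoms: none
Why: Aminolysis cleaves the phenyl acetate, an activated ester, much faster than the hindered alkyl benzoate and leaves the oxirane and the tertiary allylic alcohol untouched.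

**Compound list**

1 | hepta-1,6-diyne | C#CCCCC#C | starting material
2 | dimethyl[(1E)-2-methylhept-1-en-6-yn-1-yl]alane | C#CCCC/C(C)=C/[Al](C)C | intermediate
3 | ethyl (2E)-3-methyloct-2-en-7-ynoate | C#CCCC/C(C)=C/C(=O)OCC | intermediate
4 | (2E)-3-methyloct-2-en-7-yn-1-ol | C#CCCC/C(C)=C/CO | intermediate
5 | tert-butyldimethyl{[(2E)-3-methyloct-2-en-7-yn-1-yl]oxy}silane | C#CCCC/C(C)=C/CO[Si](C)(C)C(C)(C)C | intermediate
6 | lithium acetylide of 5 | [Li]C#CCCC/C(C)=C/CO[Si](C)(C)C(C)(C)C | intermediate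
7 | methyl (7E)-9-[(tert-butyldimethylsilyl)oxy]-7-methylnon-7-en-2-ynoate | COC(=O)C#CCCC/C(C)=C/CO[Si](C)(C)C(C)(C)C | intermediate
8 | lithium alkenyl(methyl)cuprate from syn-addition to 7 (copper on C2, cis to the new C3 methyl) | [Li+].COC(=O)/C([Cu-]C)=C(/C)CCC/C(C)=C/CO[Si](C)(C)C(C)(C)C | intermediate
9 | methyl (2Z,7E)-9-[(tert-butyldimethylsilyl)oxy]-3,7-dimethylnona-2,7-dienoate | COC(=O)/C=C(/C)CCC/C(C)=C/CO[Si](C)(C)C(C)(C)C | intermediate
10 | (2Z,7E)-9-[(tert-butyldimethylsilyl)oxy]-3,7-dimethylnona-2,7-dien-1-ol | OC/C=C(/C)CCC/C(C)=C/CO[Si](C)(C)C(C)(C)C | intermediate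
11 | {(2R,3S)-3-[(4E)-6-[(tert-butyldimethylsilyl)oxy]-4-methylhex-4-en-1-yl]-3-methyloxiran-2-yl}methanol | CC(C)(C)[Si](C)(C)OC/C=C(\C)CCC[C@]1(C)O[C@@H]1CO | intermediate
12 | (2S,3S)-3-[(4E)-6-[(tert-butyldimethylsilyl)oxy]-4-methylhex-4-en-1-yl]-3-methyloxirane-2-carbaldehyde | CC(C)(C)[Si](C)(C)OC/C=C(\C)CCC[C@]1(C)O[C@@H]1C=O | intermediate
13 | prop-2-yn-1-ol | C#CCO | starting material
14 | dimethylaluminium (2E)-3-(dimethylalumanyl)-2-methylprop-2-en-1-olate | C[Al](C)OC/C(C)=C/[Al](C)C | intermediate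
15 | (2E)-3-iodo-2-methylprop-2-en-1-ol | OC/C(C)=C/I | intermediate
16 | tert-butyl{[(2E)-3-iodo-2-methylprop-2-en-1-yl]oxy}dimethylsilane | CC(C)(C)[Si](C)(C)OC/C(C)=C/I | intermediate
17 | (1E)-3-[(tert-butyldimethylsilyl)oxy]-2-methylprop-1-en-1-yllithium | CC(C)(C)[Si](C)(C)OC/C(C)=C/[Li] | intermediate
18 | (2E)-4-[(tert-butyldimethylsilyl)oxy]-1-{(2R,3S)-3-[(4E)-6-[(tert-butyldimethylsilyl)oxy]-4-methylhex-4-en-1-yl]-3-methyloxiran-2-yl}-3-methylbut-2-en-1-ol, both C6 epimers | CC(C)(C)[Si](C)(C)OC/C=C(\C)CCC[C@]1(C)O[C@@H]1C(O)/C=C(\C)CO[Si](C)(C)C(C)(C)C | intermediate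
19 | (2E)-4-[(tert-butyldimethylsilyl)oxy]-1-{(2S,3S)-3-[(4E)-6-[(tert-butyldimethylsilyl)oxy]-4-methylhex-4-en-1-yl]-3-methyloxiran-2-yl}-3-methylbut-2-en-1-one | CC(C)(C)[Si](C)(C)OC/C=C(\C)CCC[C@]1(C)O[C@@H]1C(=O)/C=C(\C)CO[Si](C)(C)C(C)(C)C | intermediate
20 | (1R,2E)-4-[(tert-butyldimethylsilyl)oxy]-1-{(2R,3S)-3-[(4E)-6-[(tert-butyldimethylsilyl)oxy]-4-methylhex-4-en-1-yl]-3-methyloxiran-2-yl}-3-methylbut-2-en-1-ol (4S,5R,6R) | CC(C)(C)[Si](C)(C)OC/C=C(\C)CCC[C@]1(C)O[C@@H]1[C@H](O)/C=C(\C)CO[Si](C)(C)C(C)(C)C | intermediate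
21 | tris-silyl ether of 20 (C6, C8 and C12 OTBS; 4S,5R,6R) | CC(C)(C)[Si](C)(C)OC/C=C(\C)CCC[C@]1(C)O[C@@H]1[C@H](O[Si](C)(C)C(C)(C)C)/C=C(\C)CO[Si](C)(C)C(C)(C)C | intermediate
22 | C8,C12-diol (C6 OTBS; 4S,5R,6R; 9E and 7(11)E) | OC/C=C(\C)CCC[C@]1(C)O[C@@H]1[C@H](O[Si](C)(C)C(C)(C)C)/C=C(\C)CO | intermediate
23 | C8,C12-dibromide (C6 OTBS; 4S,5R,6R; 9E and 7(11)E) | BrC/C=C(\C)CCC[C@]1(C)O[C@@H]1[C@H](O[Si](C)(C)C(C)(C)C)/C=C(\C)CBr | intermediate
24 | sodium C8-thiolate of the C12-bromide | [Na+].[S-]C/C=C(\C)CCC[C@]1(C)O[C@@H]1[C@H](O[Si](C)(C)C(C)(C)C)/C=C(\C)CBr | intermediate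
25 | sodium C12-thiolate of the C8-bromide | BrC/C=C(\C)CCC[C@]1(C)O[C@@H]1[C@H](O[Si](C)(C)C(C)(C)C)/C=C(\C)C[S-].[Na+] | intermediate
26 | 13-membered thiacycle (sulfur between C8 and C12; C6 OTBS; 4S,5R,6R; 9E and 7(11)E) | S1C/C=C(\C)CCC[C@]2(C)O[C@@H]2[C@H](O[Si](C)(C)C(C)(C)C)/C=C(\C)C1 | intermediate
27 | C8-lithio derivative of 26 | S1C([Li])/C=C(\C)CCC[C@]2(C)O[C@@H]2[C@H](O[Si](C)(C)C(C)(C)C)/C=C(\C)C1 | intermediate
28 | lithium (4S,5R,6R,7R,8R,9E)-6-[(tert-butyldimethylsilyl)oxy]-4,5-epoxygermacra-9,11-diene-8-thiolate | C=C(C)[C@H]1[C@H]([S-])/C=C(\C)CCC[C@]2(C)O[C@@H]2[C@@H]1O[Si](C)(C)C(C)(C)C.[Li+] | intermediate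
29 | (4S,5R,6R,7R,8R,9E)-6-[(tert-butyldimethylsilyl)oxy]-4,5-epoxy-8-(methylsulfanyl)germacra-9,11-diene | C=C(C)[C@H]1[C@H](SC)/C=C(\C)CCC[C@]2(C)O[C@@H]2[C@@H]1O[Si](C)(C)C(C)(C)C | intermediate
30 | (4S,5R,6R,7R,8R,9E)-6-[(tert-butyldimethylsilyl)oxy]-4,5-epoxy-8-(methylsulfanyl)germacr-9-ene | CC(C)[C@H]1[C@H](SC)/C=C(\C)CCC[C@]2(C)O[C@@H]2[C@@H]1O[Si](C)(C)C(C)(C)C | intermediate
31 | S-oxide of 30 (both sulfur epimers) | CC(C)[C@H]1[C@H](S(C)=O)/C=C(\C)CCC[C@]2(C)O[C@@H]2[C@@H]1O[Si](C)(C)C(C)(C)C | intermediate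
32 | (4S,5R,6R,7S,10R,8E)-6-[(tert-butyldimethylsilyl)oxy]-4,5-epoxygermacr-8-en-10-yl methanesulfenate | CC(C)[C@H]1/C=C/[C@](C)(OSC)CCC[C@]2(C)O[C@@H]2[C@@H]1O[Si](C)(C)C(C)(C)C | intermediate
33 | (4S,5R,6R,7S,10R,8E)-6-[(tert-butyldimethylsilyl)oxy]-4,5-epoxygermacr-8-en-10-ol | CC(C)[C@H]1/C=C/[C@](C)(O)CCC[C@]2(C)O[C@@H]2[C@@H]1O[Si](C)(C)C(C)(C)C | intermediate
34 | (4S,5R,6R,7S,10R,8E)-4,5-epoxygermacr-8-ene-6,10-diol | CC(C)[C@H]1/C=C/[C@](C)(O)CCC[C@]2(C)O[C@@H]2[C@@H]1O | intermediate
35 | 4-acetoxybenzoic acid | CC(=O)Oc1ccc(cc1)C(O)=O | starting material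
36 | (4S,5R,6R,7S,10R,8E)-4,5-epoxy-10-hydroxygermacr-8-en-6-yl 4-acetoxybenzoate | CC(C)[C@H]1/C=C/[C@](C)(O)CCC[C@]2(C)O[C@@H]2[C@@H]1OC(=O)c1ccc(OC(C)=O)cc1 | intermediate
37 | (4S,5R,6R,7S,10R,8E)-4,5-epoxy-10-hydroxygermacr-8-en-6-yl 4-hydroxybenzoate (CNP0278889.1) | CC(C)[C@H]1/C=C/[C@](C)(O)CCC[C@]2(C)O[C@@H]2[C@@H]1OC(=O)c1ccc(O)cc1 | target

**Step count and risks**

Total step count: 23. Longest linear sequence: 21 (steps 1–8 and 11–23).

Most likely to fail, step 18 (Proposed new method). Lithiation may occur at the C12 methylene instead of C8, after which the anion can expel the C6 silyloxy group or shift onto C10. The allyllithium may also attack the oxirane across the ring while the sulfur shift is still slow, and facial control at C7 may erode. The fallback uses known chemistry, sets out from 22 and comes back at 33. Partial Appel bromination (CBr4, PPh3, 1 equiv) would give the C8 mono-bromide F1 together with the C12 mono-bromide F2, and both would close under Williamson conditions (NaH, THF, high dilution) to the same 13-membered diallyl ether F3. n-BuLi in THF at −78 °C would then trigger the oxygen [2,3]-Wittig ring contraction, a reaction known for 13-membered diallyl ethers and fast at a temperature where elimination and oxirane opening should not compete, to give the 8R homoallylic alcohol F4. Hydrogenation (H2, RhCl(PPh3)3) would give the isopropyl alcohol F5. Because oxygen then sits on C8, the transposition would be done stepwise: hydroxyl-directed epoxidation of C9=C10 (VO(acac)2, t-BuOOH) to the syn bis-epoxy alcohol F6, thiocarbonylation with 1,1′-thiocarbonyldiimidazole to the imidazolide F7, and Bu3SnH/AIBN in toluene at 80 °C, under which the C8 radical opens the adjacent oxirane and the C10 alkoxy radical is reduced, to reach 33.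

Second, step 17. Intermolecular thioether formation (oligomerisation) may outrun closure of the 13-membered ring, and allylic transposition may accompany the displacements. The fallback sets out from 23 and comes back at 26. Potassium thioacetate (1 equiv, DMF, −20 °C) would give the C8 thioacetate F8 and the C12 thioacetate F9, which are separated from dibromide and bis-thioacetate. K2CO3 in degassed MeOH–THF at high dilution would then release the thiolate slowly by methanolysis, so that each molecule cyclises before it meets another, and both isomers converge on 26.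

Third, step 19. The thioether may inhibit the rhodium catalyst, a rhodium hydride may migrate the isopropenyl or allyl sulfide double bonds before reduction, and the strained E ring alkene may be reduced as well. The fallback sets out from 29 and comes back at 30. Diimide generated from 2-nitrobenzenesulfonylhydrazide and Et3N (CH2Cl2, rt) is a metal-free reductant that is indifferent to sulfur, cannot isomerise alkenes and discriminates by alkene substitution; no new compound is made (F0).

**Further compounds**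

F1 | step 18 | C8 mono-bromide, C12 alcohol (C6 OTBS; 4S,5R,6R) | BrC/C=C(\C)CCC[C@]1(C)O[C@@H]1[C@H](O[Si](C)(C)C(C)(C)C)/C=C(\C)CO
F2 | step 18 | C12 mono-bromide, C8 alcohol (C6 OTBS; 4S,5R,6R) | OC/C=C(\C)CCC[C@]1(C)O[C@@H]1[C@H](O[Si](C)(C)C(C)(C)C)/C=C(\C)CBr
F3 | step 18 | 13-membered diallyl ether (oxygen between C8 and C12; C6 OTBS; 4S,5R,6R; 9E and 7(11)E) | O1C/C=C(\C)CCC[C@]2(C)O[C@@H]2[C@H](O[Si](C)(C)C(C)(C)C)/C=C(\C)C1
F4 | step 18 | 8R homoallylic alcohol: 6-[(tert-butyldimethylsilyl)oxy]-4,5-epoxygermacra-9,11-dien-8-ol | C=C(C)[C@H]1[C@H](O)/C=C(\C)CCC[C@]2(C)O[C@@H]2[C@@H]1O[Si](C)(C)C(C)(C)C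
F5 | step 18 | 6-[(tert-butyldimethylsilyl)oxy]-4,5-epoxygermacr-9-en-8-ol | CC(C)[C@H]1[C@H](O)/C=C(\C)CCC[C@]2(C)O[C@@H]2[C@@H]1O[Si](C)(C)C(C)(C)C
F6 | step 18 | 6-[(tert-butyldimethylsilyl)oxy]-4,5:9,10-diepoxygermacran-8-ol (9,10-oxirane syn to the C8 hydroxyl) | CC(C)[C@H]1[C@H](O)[C@H]3O[C@]3(C)CCC[C@]2(C)O[C@@H]2[C@@H]1O[Si](C)(C)C(C)(C)C
F7 | step 18 | O-(imidazol-1-ylthiocarbonyl) derivative of F6 at C8 | CC(C)[C@H]1[C@H](OC(=S)n3ccnc3)[C@H]4O[C@]4(C)CCC[C@]2(C)O[C@@H]2[C@@H]1O[Si](C)(C)C(C)(C)C
F8 | step 17 | C8 thioacetate, C12 bromide (C6 OTBS; 4S,5R,6R) | CC(=O)SC/C=C(\C)CCC[C@]1(C)O[C@@H]1[C@H](O[Si](C)(C)C(C)(C)C)/C=C(\C)CBr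
F9 | step 17 | C12 thioacetate, C8 bromide (C6 OTBS; 4S,5R,6R) | BrC/C=C(\C)CCC[C@]1(C)O[C@@H]1[C@H](O[Si](C)(C)C(C)(C)C)/C=C(\C)CSC(C)=O
F0 | step 19 | none | none
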